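## Structural features

The target is a ten-membered carbocycle (C1–C10) with an exocyclic methylene on C1 (C19), a carboxyl on C4 (C17), a quaternary C5 bearing a methyl group and a CH2–CO–(3-furyl) arm (C11, C12), and a second carboxyl (C18) on C10. C7=C8 and C9=C10 form a conjugated diene whose ring bonds are cis at both double bonds; in CIP terms it is 7Z,9E, because C18 outranks C1. With C1=C19 this becomes a cross-conjugated triene acid. The only stereocentres, C4 (R) and C5 (S), are neighbours: a tertiary carbon α to a carboxyl beside an all-carbon quaternary centre, with C17 and the C5 methyl on the same face once both sit in a six-membered ring. Fragile groups are the furan (peracids, singlet oxygen, strong acid), the enolisable C12 ketone, the base-sensitive C4 centre, the diene geometry and the exocyclic alkene, which can migrate into the ring. The real difficulty is the medium ring: a ten-membered carbocycle has to be made with two conjugated cis olefins next to a quaternary carbon. The key step exploits that C1 and C6 are 1,6-related. A C1–C6 bond turns the ring into a decalin whose ring A (C1–C6) holds C4 and C5 on a chair and whose ring B (C1, C6, C7–C10) is a cyclohexa-1,3-diene with exactly the diene of the target; C19 on C1 and an oxygen on C6 then form a 1,3-diol monosulfonate, whose fragmentation returns the ten-membered ring with C1=C19 in place.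

## Logic of the disconnections

**31 ⇒ 29.** No skeletal bond is cut; the two acids become methyl esters and the C12 ketone a dioxolane. The free acids and the enolisable ketone would not survive the bases and hydrides used earlier. The demand on the forward step is unmasking without epimerising C4 or moving a double bond.

**29 ⇒ 28 ⇒ 27 ⇒ 26.** The two C6–H bonds are exchanged for a carbonyl oxygen. That oxygen is the electron source of the fragmentation and cannot be avoided. The forward removal of an allylic oxygen must put hydrogen on C6 and leave the position and geometry of the diene alone; this is the weakest part of the plan.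

**26 ⇒ 25.** The transannular C1–C6 bond is restored, C1=C19 becomes C19–OMs and C6=O becomes C6–OH. The medium ring becomes a decalin, the diene geometry becomes ring-enforced, and C4/C5 move onto a chair. The forward step needs the alkoxide to fragment faster than it does anything else; the diastereomer with the C6 oxygen anti to C19 is chosen because it cannot close an oxetane.

**25 ⇒ 24 ⇒ 23 ⇒ 22.** The C19 sulfonate is traced to a silyl ether, and the C6 hydroxyl with the C7=C8 bond to a C6–C7 epoxide beside a C8 methylene. The epoxide withholds the tertiary alkoxide until the side chain is complete. The forward step needs a base that removes a C8 proton (γ to the C10 ester) and nothing else.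

**22 ⇒ 21 ⇒ 20 ⇒ 17 + 19.** The C12–furyl bond is cut and the dioxolane removed. The furan must enter after the epoxidation because it would not survive a peracid. The forward steps need addition to an aldehyde in the presence of two esters and an epoxide, and a ketalisation that leaves the epoxide closed.

**17 ⇒ 16 ⇒ 15.** The aldehyde comes from a terminal alkene (one carbon lost) and the epoxide from C6=C7. An allyl group is a robust placeholder for the two-carbon arm. The peracid must choose the trisubstituted ring alkene on the face anti to C19, and the osmium reagent the terminal alkene.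

**15 ⇒ 14 ⇒ 13.** The C10–C18 bond is cut: the ester carbon comes from carbon monoxide on the enol triflate of a C10 ketone. C1 is quaternary, so that ketone enolises only towards C9 and the C9=C10 position is unambiguous. Ring B is deliberately not closed onto a C6 carbonyl from an open dienyl arm: that carbonyl lies between two quaternary carbons, the arm would need its ester trans to C8 beside a quaternary centre, and such a closure would favour the cis ring fusion in which the C6 oxygen can displace the C19 sulfonate.

**13 ⇒ 12 ⇒ 11 ⇒ 10 ⇒ 9.** The C4–C17 bond is cut in the same way, and C4–H comes from a conjugate reduction. The forward protonation must reach C4 from the face opposite the axial C5 methyl.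

**9 ⇒ 7 + 8.** The C5–C11 bond is cut. Deconjugative alkylation of a dienolate makes C5 quaternary and moves the double bond to C6=C7, where it is needed. The allyl group must enter anti to the angular substituent.

**7 ⇒ 6 ⇒ 5.** The C5=C6 bond is cut (aldol condensation) and the C10 ketone is unmasked. The enantioselective desymmetrisation of 5 sets C1, the only source of chirality; C1 is later destroyed, after relaying to C5 and C4.

**5 ⇒ 4 ⇒ 3 ⇒ 1 + 2.** The C1–C19 bond (aldol with a one-carbon aldehyde) and the C1–C2 bond (Michael addition) are cut, leaving two commodity chemicals.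

## Other disconnections considered

**Alternative 1:** The cut is through C5–CH3 and C4–C3, made on a cyclopentanone whose ring carbons map onto C17, C4, C5, C11 and C12. The enone A2 (acetal arm = C6–C7) would take up methyl from AlMe3 under Cu(OTf)2/chiral phosphoramidite catalysis. The aluminium enolate, converted to its ate complex with MeLi, would be allylated to give cyclopentanone A1, with the allyl group (C3–C1) cis to the methyl.
- In its favour: both stereocentres, including the quaternary one, arise in one catalytic enantioselective operation, and alkylation anti to the larger acetal arm gives the relative configuration the target needs. Here the alternative is better than the chosen plan, which uses a sacrificial stereocentre and three operations (steps 4, 6, 9) for the same dyad.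
- Against it: A1 holds neither the ten-membered ring nor any of its three double bonds. The C12–C17 bond must later be cleaved, C1/C10/C19 and C8–C9 added, and the ring closed by a cyclisation that forms or tolerates a cis,cis-diene in a medium ring, which is the problem the fragmentation avoids.
- Comparison: the conjugate addition/enolate trapping is as well precedented as the fragmentation (equal), though enantioselectivity with a coordinating acetal arm on a cyclopentenone is less secure. It is shorter up to the stereodyad (about three steps against nine), but the saving is likely spent on the ring closure.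

**Alternative 2:** The cut is C17–C10. The dimethyl ester A4 of the target would come from the bicyclo[5.3.1]undecenone A3, in which C17 is a one-carbon ketone bridge between C4 and C10 and C9 carries a mesylate. NaOMe adds to the bridging ketone; the adduct breaks the C17–C10 bond antiperiplanar to C9–OMs, giving the C17 ester and C9=C10.
- In its favour: it is a fragmentation of the same family and no ring is closed. C6 stays CH2, so the alternative is better in the endgame: three steps fewer after the key step, and the weakest step of the chosen plan disappears. C4 is a bridgehead in A3 and cannot epimerise before the ring opens (also better).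
- Against it: A3 is itself a medium-ring problem. It has an eight-membered ring with a cis olefin bridged across a cyclohexanone that carries the exocyclic methylene and a quaternary β-keto ester carbon, and the C9 configuration alone decides the C9=C10 geometry. In the chosen plan a six-membered ring fixes that geometry. Methoxide also meets an unprotected, enolisable furyl ketone.
- Comparison: once the substrates exist the two fragmentations are equals in reliability. Decalin 25 is reached by annulation logic, while A3 needs a bridged-ring synthesis, so the alternative has the shorter end and the longer, less certain front.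

**Alternative 3:** The cut is the C7=C8 double bond. Diester A6 (identical with 29) would come from the eleven-membered cyclic sulfone A5, with SO2 between C7 and C8. KOH on Al2O3 with CBr2F2 brominates C8, the α-sulfonyl anion closes the episulfone, and loss of SO2 gives C7=C8.
- In its favour: a thiacycle closed by S-alkylation is among the easier medium rings, and A6 never carries oxygen on C6. The alternative reaches compound 29 without the deoxygenation and is better on that point. The Ramberg–Bäcklund reaction is as well known as the Grob fragmentation (equal).
- Against it: the new olefin geometry is set inside the ten-membered ring and depends on ring conformation, whereas the chosen plan inherits it. C8 is also the γ-position of the C10 enoate, so halogenation at C10 or migration of C9=C10 out of conjugation can compete, and the strongly basic medium threatens C4.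
- Comparison: the precursor must already hold the 9E enoate beside the C1 methylene and the C4/C5 dyad, so the work shifts to an acyclic stereocontrolled assembly and a macrocyclisation. The step count is possibly comparable, with the risk concentrated in the last carbon–carbon bond-forming event.

Key step: step 20

Remark: the target's numbering C1–C19 is kept for all intermediates; C1 and C6 of the decalin are sacrificial stereocentres, and the precursor is made as the trans-fused diastereomer (C6–OH anti to C19), which cannot form an oxetane and arises from epoxidation anti to the angular group.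

## Route

Step 1
Reactants: 1 cyclohexane-1,3-dione; 2 pent-1-en-3-one (ethyl vinyl ketone)
Product: 3 2-(3-oxopentyl)cyclohexane-1,3-dione
Conditions: H2O, rt (1 in excess)
Reagents that add atoms: none
Why: Michael addition of the acidic 1,3-dione to the vinyl ketone forms the C1–C2 bond; an excess of 1 suppresses double addition.

Step 2
Reactants: 3 2-(3-oxopentyl)cyclohexane-1,3-dione
Product: 4 2-(hydroxymethyl)-2-(3-oxopentyl)cyclohexane-1,3-dione
Conditions: 37% aq. CH2O, KHCO3 (cat.), THF–H2O, 0 °C
Reagents that add atoms: formaldehyde, C=O
Why: Aldol addition (hydroxymethylation) of the 2-alkyl-1,3-dione enolate to formaldehyde makes C1 quaternary and brings in C19; only the dione is acidic enough to react under bicarbonate, and a cold, near-neutral work-up avoids the retro-aldol.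

Step 3
Reactants: 4 2-(hydroxymethyl)-2-(3-oxopentyl)cyclohexane-1,3-dione
Product: 5 2-[(tert-butyldiphenylsilyloxy)methyl]-2-(3-oxopentyl)cyclohexane-1,3-dione
Conditions: TBDPSCl, imidazole, CH2Cl2, 0 °C → rt
Reagents that add atoms: tert-butyl(chloro)diphenylsilane, CC(C)(C)[Si](Cl)(c1ccccc1)c1ccccc1
Why: Silylation of the primary alcohol blocks the retro-aldol; the acid-stable ether is chosen to last through the acidic steps 4, 5 and 9 and the basic steps 6, 7, 10 and 17.

Step 4
Reactants: 5 2-[(tert-butyldiphenylsilyloxy)methyl]-2-(3-oxopentyl)cyclohexane-1,3-dione
Product: 6 (8aR)-8a-[(tert-butyldiphenylsilyloxy)methyl]-5-methyl-3,4,8,8a-tetrahydronaphthalene-1,6(2H,7H)-dione (C4 enone with C5 methyl, C10 ketone)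
Conditions: D-phenylalanine (1 equiv), (1R)-(−)-10-camphorsulfonic acid (0.5 equiv), DMF, 30 → 65 °C
Reagents that add atoms: none
Why: Hajos–Parrish–Eder–Sauer–Wiechert aldol condensation (the ring-closing half of a Robinson annulation): the amino acid enamine of the side-chain ketone attacks one of the two enantiotopic ring carbonyls (6-enolendo-exo-trig), closing ring A and setting C1, and dehydration gives the C5=C6 enone. The D-amino acid is chosen because the R centre relays to the required C5 configuration through the anti alkylation of step 6.

Step 5
Reactants: 6 bicyclic enedione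
Product: 7 C10 ethylene ketal of 6 (spiro-1,3-dioxolane at the saturated ketone; C4 enone retained)
Conditions: ethylene glycol, p-TsOH·H2O (cat.), 4 Å molecular sieves, CH2Cl2, rt
Reagents that add atoms: ethane-1,2-diol, OCCO
Why: Acid-catalysed ketalisation is selective for the saturated C10 ketone over the conjugated C4 enone, the usual order for such enediones; it shields C10 from the strong base of step 6.

Step 6
Reactants: 7 enone ketal; 8 allyl bromide
Product: 9 C5-allyl β,γ-unsaturated ketone (C4 ketone; C5 methyl cis and allyl trans to the angular CH2OTBDPS; C6=C7; C10 dioxolane)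
Conditions: KOt-Bu (1.2 equiv), t-BuOH–THF, 0 °C; then 8, 0 °C → rt
Reagents that add atoms: none
Why: Deconjugative α-alkylation of the enone: tert-butoxide removes a C7 proton and the extended dienolate is allylated at C5, which becomes quaternary while the double bond moves to C6=C7. The electrophile should enter anti to the axial angular CH2OTBDPS group, so the C5 methyl ends cis to C19, the arrangement that maps onto C5 (S) of the target.

Step 7
Reactants: 9 C5-allyl ketone
Product: 10 C4 enol triflate (C3=C4–OTf)
Conditions: KN(SiMe3)2, PhNTf2, THF, −78 → 0 °C
Reagents that add atoms: N-phenylbis(trifluoromethanesulfonimide), O=S(=O)(N(c1ccccc1)S(=O)(=O)C(F)(F)F)C(F)(F)F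
Why: O-sulfonylation of the ketone enolate; C5 is quaternary, so enolisation can only go towards C3.

Step 8
Reactants: 10 C4 enol triflate
Product: 11 α,β-unsaturated methyl ester (C3=C4–C17O2Me)
Conditions: Pd(OAc)2 (5 mol%), PPh3, CO (1 atm), MeOH, Et3N, DMF, 60 °C
Reagents that add atoms: carbon monoxide, [C-]#[O+]; methanol, CO
Why: Palladium-catalysed methoxycarbonylation of the alkenyl triflate (oxidative addition to zerovalent palladium, CO insertion, methanolysis) installs C17; methanol in excess intercepts the acylpalladium before it can add to the allyl group.

Step 9
Reactants: 11 unsaturated ester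
Product: 13 keto ester (C10 ketone free; C4 ester cis to the C5 methyl), via ketal ester 12 (not isolated)
Conditions: Mg, MeOH, 0 °C → rt; then 2 M HCl, THF, rt
Reagents that add atoms: water, O
Why: Dissolving-metal conjugate reduction of the enoate leaves the isolated alkenes alone. The ester enolate should be protonated at C4 from the face opposite the axial C5 methyl and C19, which puts the hydrogen on the allyl side and the ester equatorial, cis to the methyl, as in the target. The acidic work-up then hydrolyses the C10 dioxolane while the TBDPS ether persists.

Step 10
Reactants: 13 keto ester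
Product: 14 C10 enol triflate (C9=C10–OTf)
Conditions: KN(SiMe3)2 (1.05 equiv), PhNTf2, THF, −78 °C
Reagents that add atoms: N-phenylbis(trifluoromethanesulfonimide), O=S(=O)(N(c1ccccc1)S(=O)(=O)C(F)(F)F)C(F)(F)F
Why: The ketone is more acidic than the hindered C4 ester and C1 is quaternary, so one equivalent of base gives the C9 enolate only and the triflate fixes the future C9=C10 bond.

Step 11
Reactants: 14 C10 enol triflate
Product: 15 diester with the ring B 1,4-diene (C6=C7 and C9=C10–C18O2Me)
Conditions: Pd(OAc)2 (5 mol%), PPh3, CO (1 atm), MeOH, Et3N, DMF, 60 °C
Reagents that add atoms: carbon monoxide, [C-]#[O+]; methanol, CO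
Why: A second palladium-catalysed methoxycarbonylation installs C18 on C10; triethylamine is too weak to move the skipped diene into conjugation.

Step 12
Reactants: 15 skipped-diene diester
Product: 16 C6–C7 epoxide with the oxygen trans to C19
Conditions: mCPBA (1.1 equiv), NaHCO3, CH2Cl2, 0 °C
Reagents that add atoms: 3-chloroperoxybenzoic acid, O=C(OO)c1cccc(Cl)c1
Why: Prilezhaev epoxidation of the most electron-rich alkene: the trisubstituted C6=C7 bond should react well before the deactivated enoate and the monosubstituted allyl group. The peracid approaches opposite the axial C19 and C5-methyl groups, which sets C6 and C7 with the oxygen anti to C19.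

Step 13
Reactants: 16 epoxide
Product: 17 aldehyde (C5–C11H2–C12HO)
Conditions: OsO4 (2 mol%), NaIO4, 2,6-lutidine, dioxane–H2O, rt
Reagents that add atoms: osmium tetroxide, O=[Os](=O)(=O)=O; sodium periodate, [Na+].[O-][I](=O)(=O)=O
Why: Lemieux–Johnson cleavage of the terminal alkene; the electron-poor enoate is not dihydroxylated and the lutidine buffer keeps the epoxide closed.

Step 14
Reactants: 17 aldehyde; 18 3-bromofuran
Product: 20 furan-3-yl carbinol (mixture of C12 epimers), via 3-furyllithium 19 (not isolated)
Conditions: 18, n-BuLi, THF, −78 °C; then 17, −78 °C; aq. NH4Cl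
Reagents that add atoms: none
Why: Bromine–lithium exchange gives the 3-lithiofuran, kept at −78 °C so that it does not isomerise to the 2-lithio species; it adds to the aldehyde far faster than to the hindered esters or the epoxide. The C12 epimers converge in step 15.

Step 15
Reactants: 20 furyl carbinol
Product: 21 furan-3-yl ketone
Conditions: Dess–Martin periodinane, NaHCO3, CH2Cl2, rt
Reagents that add atoms: none
Why: Dess–Martin oxidation under buffered, non-acidic conditions spares furan and epoxide; oxidising the crude carbinol at once also pre-empts lactonisation of the δ-hydroxy ester.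

Step 16
Reactants: 21 furyl ketone
Product: 22 C12 dioxolane (epoxy enoate ketal)
Conditions: Me3SiOCH2CH2OSiMe3, Me3SiOTf (5 mol%), CH2Cl2, −78 → −20 °C; pyridine quench
Reagents that add atoms: 1,2-bis(trimethylsilyloxy)ethane, C[Si](C)(C)OCCO[Si](C)(C)C
Why: Aprotic silyl-transfer ketalisation protects the C12 ketone, which would otherwise form a cyclic hemiketal with the C6 hydroxyl once that is freed and would be reduced in step 21. Catalytic silyl triflate at low temperature is chosen to leave the hindered epoxide and the furan untouched.

Step 17
Reactants: 22 epoxy enoate ketal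
Product: 23 C6 hydroxy dienoate (C7=C8–C9=C10 diene, C19 still silylated)
Conditions: LiN(SiMe3)2 (1.5 equiv), THF, −78 → 0 °C; aq. NH4Cl
Reagents that add atoms: none
Why: Base-induced eliminative epoxide opening (vinylogous E1cB): deprotonation at C8, γ to the C10 ester, and expulsion of the C7–O bond give the tertiary C6 alkoxide and the conjugated dienoate. C8 carries the only hydrogens β to the epoxide, so there is no regiochemical alternative.

Step 18
Reactants: 23 silyl ether
Product: 24 diol (tertiary C6–OH, primary C19–OH)
Conditions: Bu4NF, AcOH, THF, rt
Reagents that add atoms: none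
Why: Fluoride cleaves the TBDPS ether; acetic acid buffering keeps the medium from becoming basic enough to epimerise C4.

Step 19
Reactants: 24 diol
Product: 25 angular hydroxy mesylate (fragmentation precursor)
Conditions: MsCl (1.1 equiv), Et3N, CH2Cl2, −20 °C
Reagents that add atoms: methanesulfonyl chloride, CS(=O)(=O)Cl
Why: Sulfonylation of the primary C19 alcohol only; the tertiary C6 alcohol lies between two quaternary carbons and does not react, and triethylamine is too weak to form the alkoxide that triggers fragmentation.

Step 20
Reactants: 25 angular hydroxy mesylate
Product: 26 C6-oxo ten-membered triene diester (C12 dioxolane)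
Conditions: KOt-Bu (1.1 equiv), THF, 0 °C, short reaction time; pH 7 buffer
Reagents that add atoms: none
Why: Wharton–Grob fragmentation of a 1,3-diol monosulfonate: tert-butoxide deprotonates the C6 hydroxyl, the alkoxide pushes into the C6–C1 bond, and that bond breaks in concert with formation of the C1=C19 double bond and loss of mesylate from C19, leaving the C6 ketone. The closest known reaction type is the base-induced fragmentation of decalin 1,3-diol monosulfonates to cyclodecenones. The ten-membered ring is not closed by a cyclisation but uncovered by cleaving the bond shared by rings A and B, so no cyclisation entropy or ring-closure mode is involved, and the cis geometry at C7=C8 and C9=C10 is carried over from the cyclohexadiene. No stereocentre is created: C1 and C6 become trigonal, C4 and C5 are untouched. Only chemoselectivity is required. The C19–OMs bond rotates freely into the antiperiplanar alignment with C1–C6; the anti arrangement of the C6 oxygen and C19 rules out oxetane formation; C19 is neopentylic without β-hydrogens, so substitution and elimination are excluded. The dioxolane prevents hemiketal trapping of the alkoxide, the C17 ester is trans to it, and the C18 ester cannot lactonise without a bridgehead double bond. One equivalent of base and a short time at 0 °C should keep C4 from epimerising and the new dienone from adding alkoxide.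

Step 21
Reactants: 26 dienone
Product: 27 C6 allylic alcohol (mixture of C6 epimers)
Conditions: NaBH4, CeCl3·7H2O, MeOH, −40 °C
Reagents that add atoms: none
Why: Luche 1,2-reduction of the hindered dienone without conjugate reduction, leaving esters and ketal; the C6 epimers are inconsequential because the centre is removed in step 23.

Step 22
Reactants: 27 allylic alcohol
Product: 28 C6 methyl carbonate
Conditions: ClCO2Me, pyridine, DMAP (cat.), CH2Cl2, 0 °C
Reagents that add atoms: methyl chloroformate, COC(=O)Cl
Why: Acylation to the allylic carbonate, the leaving group for palladium ionisation; crude 27 is used directly to forestall lactonisation onto the C17 ester.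

Step 23
Reactants: 28 allylic carbonate
Product: 29 ten-membered triene dimethyl ester (C6 now CH2, C12 dioxolane)
Conditions: Pd2(dba)3 (2.5 mol%), PBu3 (10 mol%), HCO2H, Et3N, THF, rt
Reagents that add atoms: none
Why: Palladium-catalysed formate hydrogenolysis of an allylic carbonate (Tsuji–Trost ionisation, decarboxylation of the palladium formate, hydride delivery). With the trialkylphosphine the hydride goes to the more hindered allyl terminus remote from palladium, here C6 next to the quaternary C5, which also restores the conjugated dienoate. Fast inner-sphere hydride transfer should outrun syn–anti isomerisation, so the cis geometry is expected to persist.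

Step 24
Reactants: 29 triene dimethyl ester
Product: 31 target diacid CNP0137484.1, via diacid ketal 30 (not isolated)
Conditions: Me3SnOH (10 equiv), ClCH2CH2Cl, 75 °C; then 1 M HCl, THF, rt
Reagents that add atoms: trimethyltin hydroxide, C[Sn](C)(C)O; water, O
Why: Near-neutral ester cleavage by the tin hydroxide avoids the enolisation of C4 and the migration of the exocyclic double bond that hot aqueous hydroxide could cause; the acidic work-up frees both acids and hydrolyses the aryl ketone dioxolane.

## Compound list

1 | cyclohexane-1,3-dione | O=C1CCCC(=O)C1 | starting material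
2 | pent-1-en-3-one (ethyl vinyl ketone) | CCC(=O)C=C | starting material
3 | 2-(3-oxopentyl)cyclohexane-1,3-dione | CCC(=O)CCC1C(=O)CCCC1=O | intermediate
4 | 2-(hydroxymethyl)-2-(3-oxopentyl)cyclohexane-1,3-dione | CCC(=O)CCC1(CO)C(=O)CCCC1=O | intermediate
5 | 2-[(tert-butyldiphenylsilyloxy)methyl]-2-(3-oxopentyl)cyclohexane-1,3-dione | CCC(=O)CCC1(CO[Si](c2ccccc2)(c2ccccc2)C(C)(C)C)C(=O)CCCC1=O | intermediate
6 | (8aR)-8a-[(tert-butyldiphenylsilyloxy)methyl]-5-methyl-3,4,8,8a-tetrahydronaphthalene-1,6(2H,7H)-dione | O=C1CCCC2=C(C)C(=O)CC[C@@]12CO[Si](c1ccccc1)(c1ccccc1)C(C)(C)C | intermediate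
7 | C10 ethylene ketal of 6 (C4 enone retained) | C1COC2(O1)CCCC3=C(C)C(=O)CC[C@@]23CO[Si](c1ccccc1)(c1ccccc1)C(C)(C)C | intermediate
8 | allyl bromide (3-bromoprop-1-ene) | C=CCBr | starting material
9 | C5-allyl C4 ketone, methyl cis and allyl trans to C19, C6=C7, C10 dioxolane | C1COC2(O1)CCC=C3[C@@](C)(CC=C)C(=O)CC[C@@]23CO[Si](c1ccccc1)(c1ccccc1)C(C)(C)C | intermediate
10 | C4 enol triflate of 9 (C3=C4–OTf) | C1COC2(O1)CCC=C3[C@@](C)(CC=C)C(OS(=O)(=O)C(F)(F)F)=CC[C@@]23CO[Si](c1ccccc1)(c1ccccc1)C(C)(C)C | intermediate
11 | C3=C4 unsaturated C17 methyl ester, C10 dioxolane | C1COC2(O1)CCC=C3[C@@](C)(CC=C)C(C(=O)OC)=CC[C@@]23CO[Si](c1ccccc1)(c1ccccc1)C(C)(C)C | intermediate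
12 | saturated C4 ester (ester cis to C5 methyl), C10 dioxolane | C1COC2(O1)CCC=C3[C@@](C)(CC=C)[C@H](C(=O)OC)CC[C@@]23CO[Si](c1ccccc1)(c1ccccc1)C(C)(C)C | intermediate (not isolated)
13 | keto ester: as 12 with free C10 ketone | O=C1CCC=C2[C@@](C)(CC=C)[C@H](C(=O)OC)CC[C@@]12CO[Si](c1ccccc1)(c1ccccc1)C(C)(C)C | intermediate
14 | C10 enol triflate (C9=C10–OTf) | O=S(=O)(OC1=CCC=C2[C@@](C)(CC=C)[C@H](C(=O)OC)CC[C@@]12CO[Si](c3ccccc3)(c3ccccc3)C(C)(C)C)C(F)(F)F | intermediate
15 | diester with ring B 1,4-diene (C6=C7, C9=C10–CO2Me) | COC(=O)C1=CCC=C2[C@@](C)(CC=C)[C@H](C(=O)OC)CC[C@@]12CO[Si](c1ccccc1)(c1ccccc1)C(C)(C)C | intermediate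
16 | C6–C7 epoxide of 15, oxygen trans to C19 | COC(=O)C1=CC[C@H]3O[C@]32[C@@](C)(CC=C)[C@H](C(=O)OC)CC[C@@]12CO[Si](c1ccccc1)(c1ccccc1)C(C)(C)C | intermediate
17 | aldehyde (C5–CH2–CHO) | COC(=O)C1=CC[C@H]3O[C@]32[C@@](C)(CC=O)[C@H](C(=O)OC)CC[C@@]12CO[Si](c1ccccc1)(c1ccccc1)C(C)(C)C | intermediate
18 | 3-bromofuran | Brc1ccoc1 | starting material
19 | 3-furyllithium (furan-3-yllithium) | [Li]c1ccoc1 | intermediate (not isolated)
20 | furan-3-yl carbinol, mixture of C12 epimers | COC(=O)C1=CC[C@H]3O[C@]32[C@@](C)(CC(O)c4ccoc4)[C@H](C(=O)OC)CC[C@@]12CO[Si](c1ccccc1)(c1ccccc1)C(C)(C)C | intermediate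
21 | furan-3-yl ketone | COC(=O)C1=CC[C@H]3O[C@]32[C@@](C)(CC(=O)c4ccoc4)[C@H](C(=O)OC)CC[C@@]12CO[Si](c1ccccc1)(c1ccccc1)C(C)(C)C | intermediate
22 | C12 dioxolane of 21 (epoxy enoate ketal) | COC(=O)C1=CC[C@H]3O[C@]32[C@@](C)(CC4(OCCO4)c4ccoc4)[C@H](C(=O)OC)CC[C@@]12CO[Si](c1ccccc1)(c1ccccc1)C(C)(C)C | intermediate
23 | C6 hydroxy dienoate, C19 TBDPS ether | COC(=O)C1=CC=C[C@]2(O)[C@@](C)(CC3(OCCO3)c3ccoc3)[C@H](C(=O)OC)CC[C@@]12CO[Si](c1ccccc1)(c1ccccc1)C(C)(C)C | intermediate
24 | diol (C6–OH, C19–OH) | COC(=O)C1=CC=C[C@]2(O)[C@@](C)(CC3(OCCO3)c3ccoc3)[C@H](C(=O)OC)CC[C@@]12CO | intermediate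
25 | angular hydroxy mesylate of the hexahydronaphthalene dienoate (trans-fused; fragmentation precursor) | COC(=O)C1=CC=C[C@]2(O)[C@@](C)(CC3(OCCO3)c3ccoc3)[C@H](C(=O)OC)CC[C@@]12COS(C)(=O)=O | intermediate
26 | C6-oxo ten-membered triene diester, C12 dioxolane | C=C1CC[C@@H](C(=O)OC)[C@](C)(CC2(OCCO2)c2ccoc2)C(=O)/C=C\C=C/1C(=O)OC | intermediate
27 | C6 allylic alcohol, mixture of C6 epimers | C=C1CC[C@@H](C(=O)OC)[C@](C)(CC2(OCCO2)c2ccoc2)C(O)/C=C\C=C/1C(=O)OC | intermediate
28 | C6 methyl carbonate, mixture of C6 epimers | C=C1CC[C@@H](C(=O)OC)[C@](C)(CC2(OCCO2)c2ccoc2)C(OC(=O)OC)/C=C\C=C/1C(=O)OC | intermediate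
29 | ten-membered triene dimethyl ester, C12 dioxolane | C=C1CC[C@@H](C(=O)OC)[C@](C)(CC2(OCCO2)c2ccoc2)C/C=C\C=C/1C(=O)OC | intermediate
30 | diacid with C12 dioxolane | C=C1CC[C@@H](C(=O)O)[C@](C)(CC2(OCCO2)c2ccoc2)C/C=C\C=C/1C(=O)O | intermediate (not isolated)
31 | CNP0137484.1 (4R,5S in the numbering used here) | C=C1CC[C@@H](C(=O)O)[C@](C)(CC(=O)c2ccoc2)C/C=C\C=C/1C(=O)O | target

## Step count and least certain steps

Total step count: 24. Longest linear sequence: 24 steps (1 or 2 → 31): 19 steps to precursor 25, the key step, and 4 steps after it. Compounds 8 and 18 each enter in a single step.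

**Step 20 (key step).** The most likely failure is base-mediated diversion after or beside the fragmentation: enolisation at C4 by tert-butoxide, or conjugate addition and oligomerisation of the new dienone while free alkoxide base is present. The fragmentation could also be slow if the neopentylic mesylate is reluctant to adopt the anti alignment next to the axial C5 methyl. Fallback: generate the alkoxide by the epoxide opening itself, with no external alkoxide. Setting out from 22, Bu4NF/AcOH gives the epoxy alcohol F1 and MsCl/Et3N the epoxy mesylate F2. LiN(SiMe3)2 in THF at −78 → 0 °C then opens the epoxide as in step 17, and the lithium alkoxide of 25 so formed should fragment in the same flask. The route is rejoined at 26.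

**Step 23.** The risk is hydride transfer to C8 or C10 of the pentadienyl palladium intermediate (skipped or deconjugated dienes), or syn–anti equilibration of the allyl ligand that turns C7=C8 trans. Fallback: a radical deoxygenation without a metal–allyl species. Setting out from 27, 1,1′-thiocarbonyldiimidazole/DMAP gives the imidazole-1-carbothioate F3. Bu3SnH/AIBN in toluene at 80 °C (Barton–McCombie) should then transfer hydrogen to C6, the terminus that gives the fully conjugated dienoate. The route is rejoined at 29.

**Step 16.** The risk is Lewis-acid opening or Wagner–Meerwein rearrangement at the fully substituted C6 end of the epoxide during ketalisation, together with slow ketalisation of a hindered aryl ketone. Fallback: remove the epoxide before the ketone is protected. Setting out from 21, LiN(SiMe3)2 (2.5 equiv) and then Me3SiCl open the epoxide and silylate the C6 alkoxide. A mild aqueous work-up returns the ketone from its labile silyl enol ether and leaves the C6 trimethylsilyl ether keto dienoate F4. The same silyl-transfer ketalisation gives its C12 dioxolane F5, and Bu4NF removes both silyl groups. The route is rejoined at 24.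

**Step 4.** The risk is low enantioselectivity and slow enamine formation, because a bulky oxygenated angular substituent and an ethyl ketone both depart from the usual substrates of this aldol cyclisation. Fallback: resolution instead of asymmetric catalysis. Setting out from 5, pyrrolidine/AcOH gives the racemic enedione F6, which is separated on a chiral stationary phase; the antipode F7 is discarded. The route is rejoined at 6.

**Step 6.** The risk is O-allylation of the dienolate, a second alkylation at C3, or incomplete facial selectivity. Fallback: decarboxylative allylation. Setting out from 7, KOt-Bu in THF and then allyl chloroformate at −78 °C give the allyl dienol carbonate F8. Pd(PPh3)4 (cat.) in THF then recombines the dienolate and the allyl cation at C5 with loss of CO2 (Tsuji allylation), again anti to the angular group. The route is rejoined at 9.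

## Further compounds

F1 | step 20 | epoxy alcohol (22 without the silyl group) | COC(=O)C1=CC[C@H]3O[C@]32[C@@](C)(CC4(OCCO4)c4ccoc4)[C@H](C(=O)OC)CC[C@@]12CO
F2 | step 20 | epoxy mesylate | COC(=O)C1=CC[C@H]3O[C@]32[C@@](C)(CC4(OCCO4)c4ccoc4)[C@H](C(=O)OC)CC[C@@]12COS(C)(=O)=O
F3 | step 23 | O-C6 imidazole-1-carbothioate of 27 | C=C1CC[C@@H](C(=O)OC)[C@](C)(CC2(OCCO2)c2ccoc2)C(OC(=S)n2ccnc2)/C=C\C=C/1C(=O)OC
F4 | step 16 | C6 trimethylsilyl ether keto dienoate | COC(=O)C1=CC=C[C@]2(O[Si](C)(C)C)[C@@](C)(CC(=O)c3ccoc3)[C@H](C(=O)OC)CC[C@@]12CO[Si](c1ccccc1)(c1ccccc1)C(C)(C)C
F5 | step 16 | C12 dioxolane of F4 | COC(=O)C1=CC=C[C@]2(O[Si](C)(C)C)[C@@](C)(CC3(OCCO3)c3ccoc3)[C@H](C(=O)OC)CC[C@@]12CO[Si](c1ccccc1)(c1ccccc1)C(C)(C)C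
F6 | step 4 | racemic enedione (racemate of 6) | O=C1CCCC2=C(C)C(=O)CCC12CO[Si](c1ccccc1)(c1ccccc1)C(C)(C)C
F7 | step 4 | (8aS)-enantiomer of 6 | O=C1CCCC2=C(C)C(=O)CC[C@]12CO[Si](c1ccccc1)(c1ccccc1)C(C)(C)C
F8 | step 6 | allyl dienol carbonate of 7 (C4–O–CO2-allyl, C4=C5, C6=C7) | C1COC2(O1)CCC=C3C(C)=C(OC(=O)OCC=C)CC[C@@]23CO[Si](c1ccccc1)(c1ccccc1)C(C)(C)C
A1 | alternative 1 | 2-allyl-3-(1,3-dioxolan-2-ylmethyl)-3-methylcyclopentanone, allyl cis to methyl | C=CC[C@@H]1[C@@](C)(CC2OCCO2)CCC1=O
A2 | alternative 1 | 3-(1,3-dioxolan-2-ylmethyl)cyclopent-2-en-1-one | O=C1CCC(CC2OCCO2)=C1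
A3 | alternative 2 | bicyclo[5.3.1]undecenone keto ester with C9 mesylate and C17 ketone bridge | C=C1CC[C@@H]2[C@](C)(CC(=O)c3ccoc3)C/C=C\[C@H](OS(C)(=O)=O)[C@@]1(C(=O)OC)C2=O
A4 | alternative 2 | dimethyl ester of the target | C=C1CC[C@@H](C(=O)OC)[C@](C)(CC(=O)c2ccoc2)C/C=C\C=C/1C(=O)OC
A5 | alternative 3 | eleven-membered cyclic sulfone (SO2 between C7 and C8) | C=C1CC[C@@H](C(=O)OC)[C@](C)(CC2(OCCO2)c2ccoc2)CCS(=O)(=O)C\C=C/1C(=O)OC
A6 | alternative 3 | target dimethyl ester with C12 dioxolane (identical with 29) | C=C1CC[C@@H](C(=O)OC)[C@](C)(CC2(OCCO2)c2ccoc2)C/C=C\C=C/1C(=O)OC
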